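**Plan**

1. Retrosynthetic cuts (labdane numbering; C17 = exocyclic CH2, side chain C11–C16): O–acetyl; C14–C15 and C13–C16 (carboalumination/acylation of a C13≡C14 alkyne); C11–C12 (propargylation of albicanal); C9–C11 (carbonylation of a C9 enol triflate); C3–C4 (ring A); C10–C1 and C10–C20 (two enolate alkylations) → (R)-carvone.
2. Enabling feature: C5 and C8 are para on ring B, so ring B + C17 + C4(C18, C19) is the p-menthane skeleton of carvone. The carvone C=O is C9, its α′-carbon is C10, its methyl is C17, and its isopropenyl carbon is C4, a latent tertiary radical.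
3. Forward: carvone is ring B; C10 is made quaternary (CH3, then a 2-sulfonylallyl tether = C1–C3); ring A is closed last by joining C3 to C4; the sulfone helper on C2 leaves in the next step.
4. The C9 ketone then becomes enol triflate → C11 ester → deconjugation to the 8(17)-ene → albicanal → side chain (C12–C16) → acetate. No protecting groups are used.
5. Stereochemistry: C5 from (R)-carvone; C10 by alkylation anti to the isopropenyl group, which fixes the trans ring fusion before ring A exists; C9 by axial protonation of a dienolate; C11 by a chiral catalyst; 13E by syn-carbometalation.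

Key step: step 5

Assumption: (S)-TRIP is taken to deliver the allenylboronate to the Si face of the aldehyde (the sense opposite to that of its enantiomer with simple aldehydes); if the sense is reversed, (R)-TRIP is used.

**Step 1**
Reactants: 1 phenyl vinyl sulfone
Product: 2 2-(phenylsulfonyl)prop-2-en-1-ol
Conditions: 37% aq. CH2O, DABCO (0.3 equiv), THF, rt
Reagents that add atoms: formaldehyde C=O
Why: Morita–Baylis–Hillman hydroxymethylation (DABCO adds to the vinyl sulfone, the α-sulfonyl carbanion traps formaldehyde, DABCO is eliminated); no stereocentre is formed.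

**Step 2**
Reactants: 2 2-(phenylsulfonyl)prop-2-en-1-ol
Product: 3 3-bromo-2-(phenylsulfonyl)prop-1-ene
Conditions: PBr3, Et2O, 0 °C
Reagents that add atoms: phosphorus tribromide BrP(Br)Br
Why: Standard conversion of a primary allylic alcohol into the bromide via its phosphite ester; no stereocentre.

**Step 3**
Reactants: 4 (R)-carvone
Product: 6 (5R)-2,6-dimethyl-5-(prop-1-en-2-yl)cyclohex-2-en-1-one (6-methylcarvone; C6 epimers), via carvone lithium dienolate 5 (not isolated)
Conditions: LDA, THF, −78 °C; MeI, −78 → −20 °C
Reagents that add atoms: iodomethane CI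
Why: Kinetic α′-deprotonation of the enone and SN2 methylation of the cross-conjugated enolate should install C20; the new centre is an epimer mixture that is made planar again in step 4.

**Step 4**
Reactants: 6 6-methylcarvone; 3 3-bromo-2-(phenylsulfonyl)prop-1-ene
Product: 8 (5S,6S)-2,6-dimethyl-6-[2-(phenylsulfonyl)prop-2-en-1-yl]-5-(prop-1-en-2-yl)cyclohex-2-en-1-one, via lithium enolate 7 (not isolated)
Conditions: LDA (1.05 equiv), THF, −78 °C; 3, −78 → −30 °C
Reagents that add atoms: none
Why: Enolate alkylation (SN2 and SN2′ paths give the same product) should create the quaternary C10, the electrophile entering anti to the neighbouring isopropenyl group so that the tether (C1) is trans and the methyl cis to the C5 substituent.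

**Step 5**
Reactants: 8 alkylated carvone
Product: 10 (4aS,8aS)-2,5,5,8a-tetramethyl-7-(phenylsulfonyl)-4a,5,6,7,8,8a-hexahydronaphthalen-1(4H)-one (C7 epimers), via tertiary C4 radical 9 (not isolated)
Conditions: Fe(acac)3 (0.5 equiv), PhSiH3 (2.5 equiv), EtOH/(CH2OH)2 5:1, 0.02 M, 60 °C
Reagents that add atoms: none
Why: An iron hydride formed from Fe(acac)3 and PhSiH3 should transfer a hydrogen atom to the CH2 terminus of the electron-neutral isopropenyl group, giving the nucleophilic tertiary radical 9 at C4, which adds to the unsubstituted terminus of the tethered vinyl sulfone; the α-sulfonyl radical is then reduced by Fe(II) and protonated by ethanol. The closest known reaction type is the iron-hydride reductive olefin coupling (Giese addition of a hydrogen-atom-transfer-derived tertiary radical to an electron-poor alkene), run here intramolecularly. Ring A (C4–C3–C2–C1–C10–C5) closes in the 6-endo-trig mode, forming the C3–C4 bond and the gem-dimethyl quaternary carbon at once, the former =CH2 becoming the second methyl. The only new stereocentre is the sulfone-bearing C2, which is uncontrolled and is erased in step 6; the ring fusion is not created here, because the trans-disposed C5–C4 and C10–C1 bonds set by carvone and by step 4 can only close to the trans-decalin. The step needs hydrogen-atom transfer to the isopropenyl group in preference to the two electron-poor alkenes, which the polarity of the iron hydride secures. It also needs 6-endo over 5-exo closure, secured because 5-exo attack would have to occur at the fully substituted sulfonyl-bearing carbon and would give a primary radical in a strained trans-hydrindane.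

**Step 6**
Reactants: 10 sulfonyl decalenone
Product: 12 (4aS,8aS)-2,5,5,8a-tetramethyl-3,4,4a,5,6,7,8,8a-octahydronaphthalen-1-yl trifluoromethanesulfonate, via lithium enolate 11 (not isolated)
Conditions: Li (6 equiv), t-BuOH (2 equiv), NH3/THF, −78 °C; isoprene; evaporate NH3; PhNTf2 (3 equiv), THF, 0 °C → rt
Reagents that add atoms: N-phenyl-bis(trifluoromethanesulfonimide) O=S(=O)(N(c1ccccc1)S(=O)(=O)C(F)(F)F)C(F)(F)F
Why: Dissolving-metal reduction should convert the enone into the only possible enolate (C9–O, C8=C9; C10 is quaternary) and at the same time cleave the alkyl–SO2Ph bond (C2 becomes CH2); O-triflation of the enolate then gives the tetrasubstituted enol triflate, with no new stereocentre.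

**Step 7**
Reactants: 12 enol triflate
Product: 13 methyl (4aS,8aS)-2,5,5,8a-tetramethyl-3,4,4a,5,6,7,8,8a-octahydronaphthalene-1-carboxylate (methyl drim-8-en-11-oate)
Conditions: Pd(OAc)2 (5 mol%), dppf, CO (1 atm), MeOH, Et3N, DMF, 60 °C
Reagents that add atoms: carbon monoxide [C-]#[O+]; methanol CO
Why: Palladium-catalysed methoxycarbonylation of a vinyl triflate (oxidative addition, CO insertion, methanolysis) should install C11, as is routine for the analogous 2,6,6-trimethylcyclohexenyl triflate.

**Step 8**
Reactants: 13 conjugated ester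
Product: 15 methyl (1S,4aS,8aS)-5,5,8a-trimethyl-2-methylidenedecahydronaphthalene-1-carboxylate (methyl albicanate), via exocyclic lithium dienolate 14 (not isolated)
Conditions: LDA (1.3 equiv), THF/DMPU, −78 → −20 °C; inverse quench into AcOH/THF, −78 °C
Reagents that add atoms: none
Why: Deconjugative protonation: the ester carbonyl should direct LDA to the syn γ-hydrogen on C17 (as in the β- to γ-cyclogeranate conversion), and kinetic α-protonation of the dienolate at C9 from the α face, anti to the axial C10 methyl, should give the 8(17)-ene with the equatorial 9β-ester (9S).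

**Step 9**
Reactants: 15 methyl albicanate
Product: 16 [(1S,4aS,8aS)-5,5,8a-trimethyl-2-methylidenedecahydronaphthalen-1-yl]methanol (albicanol)
Conditions: LiAlH4, Et2O, 0 °C
Reagents that add atoms: none
Why: Hydride reduction of the ester; the isolated exocyclic alkene and C9 are untouched.

**Step 10**
Reactants: 16 albicanol
Product: 17 (1S,4aS,8aS)-5,5,8a-trimethyl-2-methylidenedecahydronaphthalene-1-carbaldehyde (albicanal)
Conditions: Dess–Martin periodinane, NaHCO3, CH2Cl2, 0 °C; used crude
Reagents that add atoms: none
Why: Dess–Martin oxidation under buffered conditions should give the β,γ-unsaturated aldehyde without epimerisation at C9 or migration of the double bond.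

**Step 11**
Reactants: 17 albicanal; 18 allenylboronic acid pinacol ester
Product: 19 (1S)-1-[(1S,4aS,8aS)-5,5,8a-trimethyl-2-methylidenedecahydronaphthalen-1-yl]but-3-yn-1-ol
Conditions: (S)-TRIP phosphoric acid (10 mol%), 4 Å MS, toluene, 0 °C → rt; aqueous work-up
Reagents that add atoms: none
Why: Chiral-phosphoric-acid-catalysed allenylboration (SE2′ addition through a six-membered chair transition state) should form C11–C12, the catalyst directing attack to the Si face of the aldehyde to give the 11S carbinol.

**Step 12**
Reactants: 19 homopropargylic alcohol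
Product: 21 methyl (2E,5S)-5-hydroxy-3-methyl-5-[(1S,4aS,8aS)-5,5,8a-trimethyl-2-methylidenedecahydronaphthalen-1-yl]pent-2-enoate, via alkenylalane 20 (not isolated)
Conditions: Me3Al (3 equiv), Cp2ZrCl2 (0.25 equiv), CH2Cl2, 0 °C → rt; ClCO2Me, 0 °C → rt
Reagents that add atoms: trimethylaluminium C[Al](C)C; methyl chloroformate COC(Cl)=O
Why: Negishi zirconium-catalysed carboalumination should add CH3 (internal carbon) and Al (terminal carbon) syn across the alkyne, and acylation of the alkenyl–Al bond with retention should give the 13E enoate; the alcohol is masked in the flask as its aluminium alkoxide.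

**Step 13**
Reactants: 21 hydroxy enoate
Product: 22 methyl (2E,5S)-5-acetoxy-3-methyl-5-[(1S,4aS,8aS)-5,5,8a-trimethyl-2-methylidenedecahydronaphthalen-1-yl]pent-2-enoate (target)
Conditions: Ac2O, DMAP (cat.), pyridine, CH2Cl2, rt
Reagents that add atoms: acetic anhydride CC(=O)OC(C)=O
Why: DMAP-catalysed O-acetylation proceeds with retention at C11 and, under these mild basic conditions, should not eliminate to the dienoate.

**Compound list**

1 | phenyl vinyl sulfone | C=CS(=O)(=O)c1ccccc1 | starting material
2 | 2-(phenylsulfonyl)prop-2-en-1-ol | C=C(CO)S(=O)(=O)c1ccccc1 | intermediate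
3 | 3-bromo-2-(phenylsulfonyl)prop-1-ene | C=C(CBr)S(=O)(=O)c1ccccc1 | intermediate
4 | (R)-carvone, (5R)-2-methyl-5-(prop-1-en-2-yl)cyclohex-2-en-1-one | CC1=CC[C@H](CC1=O)C(C)=C | starting material
5 | lithium cross-conjugated dienolate of carvone (C1=C6, O–Li) | CC1=CC[C@@H](C(C)=C)C=C1O[Li] | intermediate
6 | (5R)-2,6-dimethyl-5-(prop-1-en-2-yl)cyclohex-2-en-1-one, C6 epimers | CC1=CC[C@@H](C(C)=C)C(C)C1=O | intermediate
7 | lithium enolate of 6 (C1=C6, O–Li) | CC1=CC[C@@H](C(C)=C)C(C)=C1O[Li] | intermediate
8 | (5S,6S)-2,6-dimethyl-6-[2-(phenylsulfonyl)prop-2-en-1-yl]-5-(prop-1-en-2-yl)cyclohex-2-en-1-one | CC1=CC[C@@H](C(C)=C)[C@](C)(CC(=C)S(=O)(=O)c2ccccc2)C1=O | intermediate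
9 | tertiary 2-propyl radical derived from 8 (radical at C4) | CC1=CC[C@@H]([C](C)C)[C@](C)(CC(=C)S(=O)(=O)c2ccccc2)C1=O | intermediate
10 | (4aS,8aS)-2,5,5,8a-tetramethyl-7-(phenylsulfonyl)-4a,5,6,7,8,8a-hexahydronaphthalen-1(4H)-one, C7 epimers | CC1=CC[C@H]2C(C)(C)CC(S(=O)(=O)c3ccccc3)C[C@]2(C)C1=O | intermediate
11 | lithium (4aS,8aS)-2,5,5,8a-tetramethyl-3,4,4a,5,6,7,8,8a-octahydronaphthalen-1-olate | CC1=C(O[Li])[C@@]2(C)CCCC(C)(C)[C@@H]2CC1 | intermediate
12 | (4aS,8aS)-2,5,5,8a-tetramethyl-3,4,4a,5,6,7,8,8a-octahydronaphthalen-1-yl trifluoromethanesulfonate | CC1=C(OS(=O)(=O)C(F)(F)F)[C@@]2(C)CCCC(C)(C)[C@@H]2CC1 | intermediate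
13 | methyl (4aS,8aS)-2,5,5,8a-tetramethyl-3,4,4a,5,6,7,8,8a-octahydronaphthalene-1-carboxylate | CC1=C(C(=O)OC)[C@@]2(C)CCCC(C)(C)[C@@H]2CC1 | intermediate
14 | exocyclic lithium dienolate of 13 (C8=C17, C9=C11, O–Li) | C=C1CC[C@H]2C(C)(C)CCC[C@]2(C)C1=C(OC)O[Li] | intermediate
15 | methyl (1S,4aS,8aS)-5,5,8a-trimethyl-2-methylidenedecahydronaphthalene-1-carboxylate | C=C1CC[C@H]2C(C)(C)CCC[C@]2(C)[C@H]1C(=O)OC | intermediate
16 | [(1S,4aS,8aS)-5,5,8a-trimethyl-2-methylidenedecahydronaphthalen-1-yl]methanol (albicanol) | C=C1CC[C@H]2C(C)(C)CCC[C@]2(C)[C@H]1CO | intermediate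
17 | (1S,4aS,8aS)-5,5,8a-trimethyl-2-methylidenedecahydronaphthalene-1-carbaldehyde (albicanal) | C=C1CC[C@H]2C(C)(C)CCC[C@]2(C)[C@H]1C=O | intermediate
18 | allenylboronic acid pinacol ester, 4,4,5,5-tetramethyl-2-(propa-1,2-dien-1-yl)-1,3,2-dioxaborolane | C=C=CB1OC(C)(C)C(C)(C)O1 | starting material
19 | (1S)-1-[(1S,4aS,8aS)-5,5,8a-trimethyl-2-methylidenedecahydronaphthalen-1-yl]but-3-yn-1-ol | C=C1CC[C@H]2C(C)(C)CCC[C@]2(C)[C@H]1[C@H](CC#C)O | intermediate
20 | (E)-alkenyl(dimethyl)alane of 19, as its O-dimethylaluminium alkoxide | C=C1CC[C@H]2C(C)(C)CCC[C@]2(C)[C@H]1[C@H](C/C(C)=C/[Al](C)C)O[Al](C)C | intermediate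
21 | methyl (2E,5S)-5-hydroxy-3-methyl-5-[(1S,4aS,8aS)-5,5,8a-trimethyl-2-methylidenedecahydronaphthalen-1-yl]pent-2-enoate | C=C1CC[C@H]2C(C)(C)CCC[C@]2(C)[C@H]1[C@H](C/C(C)=C/C(=O)OC)O | intermediate
22 | methyl (2E,5S)-5-acetoxy-3-methyl-5-[(1S,4aS,8aS)-5,5,8a-trimethyl-2-methylidenedecahydronaphthalen-1-yl]pent-2-enoate | C=C1CC[C@H]2C(C)(C)CCC[C@]2(C)[C@H]1[C@H](C/C(C)=C/C(=O)OC)OC(C)=O | target

**Step count**

Total steps: 13. Longest linear sequence: 12 steps (steps 1, 2 and 4–13, from phenyl vinyl sulfone 1 through 3 and 8 to 22). The branch from (R)-carvone 4 is 11 steps (steps 3–13), and 18 enters at step 11.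

**Steps most likely to fail**

Step 5. The tertiary radical may be reduced by the iron hydride or silane before it cyclises (net hydrogenation of the isopropenyl group), or the vinyl sulfone may oligomerise. The fallback sets out from 8 and returns at 10. Markovnikov addition of HBr (HBr/AcOH, CH2Cl2, 0 °C) to the isopropenyl group should give (5R,6S)-5-(2-bromopropan-2-yl)-2,6-dimethyl-6-[2-(phenylsulfonyl)prop-2-en-1-yl]cyclohex-2-en-1-one F1. Slow addition of Bu3SnH/AIBN (benzene, 80 °C) then generates the same C4 radical by bromine abstraction at a low, controlled hydrogen-donor concentration, which leaves the 6-endo closure to 10 more time.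

Step 8. Deprotonation may occur at the ring C7–H instead of C17–H (leading to the endocyclic Δ7 isomer), or the dienolate may be protonated at the γ-carbon and return 13. The fallback sets out from 13 and returns at 15. Irradiation at 254 nm (hexane/MeOH, catalytic 1,2-dimethylimidazole) should cause a photochemical 1,5-hydrogen shift from C17, the only γ-carbon held syn to the carbonyl, to the ester oxygen, giving the photodienol F2. Its base-catalysed ketonisation by protonation at C9 from the α face leads to 15.

Step 11. Facial selectivity at C11 may be poor if the intrinsic preference of the hindered α-chiral aldehyde opposes the catalyst (mismatched pairing). The fallback sets out from 17 and returns at 22, and uses the substrate bias instead of fighting it. Uncatalysed addition of 18 (toluene, 40 °C) should then give mainly the (1R)-epimer of 19, (1R)-1-[(1S,4aS,8aS)-5,5,8a-trimethyl-2-methylidenedecahydronaphthalen-1-yl]but-3-yn-1-ol F3. Carboalumination/acylation as in step 12, through the alkenylalane F4, gives the (5R)-hydroxy enoate F5. A Mitsunobu reaction with acetic acid (PPh3, DIAD, AcOH, toluene, 0 °C) then installs the acetate with inversion to give 22.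

**Further compounds**

F1 | step 5 | (5R,6S)-5-(2-bromopropan-2-yl)-2,6-dimethyl-6-[2-(phenylsulfonyl)prop-2-en-1-yl]cyclohex-2-en-1-one | CC1=CC[C@@H](C(C)(C)Br)[C@](C)(CC(=C)S(=O)(=O)c2ccccc2)C1=O
F2 | step 8 | photodienol of 13 (C8=C17, C9=C11, enol OH) | C=C1CC[C@H]2C(C)(C)CCC[C@]2(C)C1=C(O)OC
F3 | step 11 | (1R)-1-[(1S,4aS,8aS)-5,5,8a-trimethyl-2-methylidenedecahydronaphthalen-1-yl]but-3-yn-1-ol | C=C1CC[C@H]2C(C)(C)CCC[C@]2(C)[C@H]1[C@@H](CC#C)O
F4 | step 11 | (E)-alkenyl(dimethyl)alane of F3, as its O-dimethylaluminium alkoxide | C=C1CC[C@H]2C(C)(C)CCC[C@]2(C)[C@H]1[C@@H](C/C(C)=C/[Al](C)C)O[Al](C)C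
F5 | step 11 | methyl (2E,5R)-5-hydroxy-3-methyl-5-[(1S,4aS,8aS)-5,5,8a-trimethyl-2-methylidenedecahydronaphthalen-1-yl]pent-2-enoate | C=C1CC[C@H]2C(C)(C)CCC[C@]2(C)[C@H]1[C@@H](C/C(C)=C/C(=O)OC)O
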